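**Retrosynthetic overview**
1. Oxane ring last: 16 ⇐ 6-endo bromoetherification of the homoprenyl tertiary alcohol 15 (sets the oxane C–Br centre).
2. 15 ⇐ lactol 13 (Wittig) ⇐ γ-lactone 12; the ring C–Br/C–Cl pair comes from cyclohexene 9 by an epoxide → bromohydrin → bromonium/chloride relay.
3. Key C–C bond: γ-lactone 8 ⇐ hydroxyl-directed SmI2 coupling of the ketyl (nucleophilic carbonyl carbon) of cis-β-hydroxy ketone 5 with methyl acrylate; this sets the quaternary carbinol carbon.
4. 5 ⇐ enantioselective copper-catalysed conjugate borylation/oxidation of dienone 3 ⇐ Diels–Alder reaction of isoprene with but-3-yn-2-one.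
5. Ring order: carbocycle (step 1), temporary γ-lactone (step 3), oxane (step 9).

The Josiphos antipode used in step 2 is the one that delivers boron to the face that gives the (6S) centre; both mirror-image ligands are commercial.

**Step 1**
Reactants: 1 isoprene (2-methylbuta-1,3-diene); 2 but-3-yn-2-one
Product: 3 1-(4-methylcyclohexa-1,4-dien-1-yl)ethan-1-one
Conditions: AlCl3 (0.2 equiv), CH2Cl2, −20 → 0 °C, 1 in excess
Reagents that add atoms: none
Why: Lewis-acid-catalysed Diels–Alder reaction of the ynone gives the "para" (1,4) cyclohexa-1,4-diene regioisomer; no stereocentre is formed.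

**Step 2**
Reactants: 3 1-(4-methylcyclohexa-1,4-dien-1-yl)ethan-1-one
Product: 5 1-[(1R,6S)-6-hydroxy-4-methylcyclohex-3-en-1-yl]ethan-1-one, via cis-β-boryl ketone 4 (not isolated)
Conditions: CuCl (5 mol %), NaOtBu (7 mol %), 1-[2-(diphenylphosphino)ferrocenyl]ethyldicyclohexylphosphine (Josiphos, 6 mol %, the antipode that furnishes the 6S centre), B2pin2 (1.1 equiv), MeOH (2 equiv), THF, 0 °C; then NaBO3·4H2O, THF/H2O, 0 °C
Reagents that add atoms: bis(pinacolato)diboron, CC1(C)OB(OC1(C)C)B1OC(C)(C)C(C)(C)O1 (boron of 4); sodium perborate, O[B-]1(O)OO[B-](O)(O)OO1.[Na+].[Na+] (oxygen of 5)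
Why: Copper-catalysed enantioselective conjugate borylation puts boron on the β-carbon under ligand control (sets C-6); the boryl group sits pseudoaxial to avoid A(1,3) strain with the enolate, so kinetic protonation by MeOH occurs anti to it and gives the cis ketone (sets C-1), and perborate oxidation of C–B proceeds with retention.

**Step 3 (key step)**
Reactants: 5 1-[(1R,6S)-6-hydroxy-4-methylcyclohex-3-en-1-yl]ethan-1-one; 6 methyl acrylate
Product: 8 (5S)-5-[(1R,6S)-6-hydroxy-4-methylcyclohex-3-en-1-yl]-5-methyloxolan-2-one, via γ-hydroxy ester 7 (not isolated)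
Conditions: SmI2 (2.5 equiv, 0.1 M in THF), 6 (3 equiv), t-BuOH (2 equiv), THF, −78 → 0 °C; aq. NH4Cl
Reagents that add atoms: none
Why: Hydroxyl-directed SmI2 ketyl–olefin coupling with lactonisation: trivalent samarium bridges the C-6 oxygen and the ketyl oxygen in a six-membered chelate, and the nucleophilic ketyl carbon adds to the acrylate β-carbon on the face flanked by H-1 rather than ring C-2 (Cram-chelate sense), which gives the (S) quaternary carbinol.

**Step 4**
Reactants: 8 (5S)-5-[(1R,6S)-6-hydroxy-4-methylcyclohex-3-en-1-yl]-5-methyloxolan-2-one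
Product: 9 (1S,6R)-3-methyl-6-[(2S)-2-methyl-5-oxooxolan-2-yl]cyclohex-3-en-1-yl 2,2,2-trifluoroacetate
Conditions: (CF3CO)2O (1.5 equiv), pyridine (3 equiv), CH2Cl2, 0 °C
Reagents that add atoms: trifluoroacetic anhydride, O=C(OC(=O)C(F)(F)F)C(F)(F)F
Why: O-Acylation masks the secondary alcohol as an acid-stable, poorly participating ester that i-Bu2AlH removes in step 7; no stereocentre is touched.

**Step 5**
Reactants: 9 (1S,6R)-3-methyl-6-[(2S)-2-methyl-5-oxooxolan-2-yl]cyclohex-3-en-1-yl 2,2,2-trifluoroacetate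
Product: 10 (1S,3S,4R,6R)-1-methyl-4-[(2S)-2-methyl-5-oxooxolan-2-yl]-7-oxabicyclo[4.1.0]heptan-3-yl 2,2,2-trifluoroacetate (epoxide anti to the ester and to the lactone-bearing carbon)
Conditions: mCPBA (1.3 equiv), CH2Cl2, 0 °C
Reagents that add atoms: 3-chloroperoxybenzoic acid, OOC(=O)c1cccc(Cl)c1
Why: Prilezhaev epoxidation: the pseudoaxial trifluoroacetoxy group, which has no O–H to direct the peracid, shields its own face, so oxygen is delivered to the opposite face.

**Step 6**
Reactants: 10 (1S,3S,4R,6R)-1-methyl-4-[(2S)-2-methyl-5-oxooxolan-2-yl]-7-oxabicyclo[4.1.0]heptan-3-yl 2,2,2-trifluoroacetate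
Product: 12 (1S,2R,4S,5S)-4-bromo-5-chloro-5-methyl-2-[(2S)-2-methyl-5-oxooxolan-2-yl]cyclohexyl 2,2,2-trifluoroacetate, via diaxial bromohydrin 11 (not isolated)
Conditions: HBr (1.05 equiv, anhydrous, titrated CH2Cl2 solution), CH2Cl2, −78 → −40 °C; then SOCl2 (1.5 equiv), pyridine (3 equiv), −40 → 23 °C; then 40 °C, 4 h
Reagents that add atoms: hydrogen bromide, Br; thionyl chloride, O=S(Cl)Cl
Why: Bromide opens the protonated epoxide at the tertiary carbon in the trans-diaxial (Fürst–Plattner, Markovnikov) sense, which places Br on the side-chain face; after O-sulfinylation the anti-periplanar bromine expels the C–O bond to form a bromonium ion on that face, and chloride opens it at the more substituted carbon from the other face (anchimerically assisted substitution with 1,2-bromine shift), giving the trans-diequatorial tertiary chloride/secondary bromide, while any diaxial 1-bromo-2-chloro regioisomer converges on it by the diaxial→diequatorial dihalide rearrangement on warming.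

**Step 7**
Reactants: 12 (1S,2R,4S,5S)-4-bromo-5-chloro-5-methyl-2-[(2S)-2-methyl-5-oxooxolan-2-yl]cyclohexyl 2,2,2-trifluoroacetate
Product: 13 (5S)-5-[(1R,2S,4S,5S)-5-bromo-4-chloro-2-hydroxy-4-methylcyclohexyl]-5-methyloxolan-2-ol (lactol, anomer mixture, used crude)
Conditions: i-Bu2AlH (3.5 equiv), CH2Cl2, −78 °C; Rochelle-salt work-up (no acid, no silica)
Reagents that add atoms: none
Why: Partial hydride reduction of the γ-lactone to the lactol, which also cleaves the trifluoroacetate; the alkyl halides are inert at −78 °C and no ring stereocentre changes.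

**Step 8**
Reactants: 13 (5S)-5-[(1R,2S,4S,5S)-5-bromo-4-chloro-2-hydroxy-4-methylcyclohexyl]-5-methyloxolan-2-ol; 14 isopropyltriphenylphosphonium iodide
Product: 15 (1S,2R,4S,5S)-4-bromo-5-chloro-2-[(2S)-2-hydroxy-6-methylhept-5-en-2-yl]-5-methylcyclohexan-1-ol
Conditions: 14 (4 equiv), n-BuLi (3.9 equiv), THF, 0 °C; then 13, −78 → 23 °C
Reagents that add atoms: none
Why: Wittig olefination of the open hydroxy-aldehyde form of the lactol with the non-stabilised isopropylidene ylide gives the trisubstituted alkene; the equatorial ring C–Br and C–Cl bonds are poorly aligned for ring E2, so the halides survive.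

**Step 9**
Reactants: 15 (1S,2R,4S,5S)-4-bromo-5-chloro-2-[(2S)-2-hydroxy-6-methylhept-5-en-2-yl]-5-methylcyclohexan-1-ol
Product: 16 (1S,2R,4S,5S)-4-bromo-2-[(2S,5R)-5-bromo-2,6,6-trimethyloxan-2-yl]-5-chloro-5-methylcyclohexan-1-ol (target)
Conditions: 2,4,4,6-tetrabromocyclohexa-2,5-dien-1-one (TBCO, 1.1 equiv), MeNO2, 0 → 23 °C
Reagents that add atoms: 2,4,4,6-tetrabromocyclohexa-2,5-dien-1-one, O=C1C(Br)=CC(Br)(Br)C=C1Br
Why: Bromonium-induced 6-endo (Markovnikov) etherification: the tertiary hydroxyl attacks the dimethyl-substituted alkene carbon anti to bromine through a chair transition state with the cyclohexyl group equatorial, so Br ends equatorial and trans to the cyclohexyl group (5R).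

**Compound list**
1 | isoprene (2-methylbuta-1,3-diene) | CC(=C)C=C | starting material
2 | but-3-yn-2-one | CC(=O)C#C | starting material
3 | 1-(4-methylcyclohexa-1,4-dien-1-yl)ethan-1-one | CC(=O)C1=CCC(C)=CC1 | intermediate
4 | 1-[(1R,6S)-4-methyl-6-(4,4,5,5-tetramethyl-1,3,2-dioxaborolan-2-yl)cyclohex-3-en-1-yl]ethan-1-one | CC(=O)[C@@H]1CC=C(C)C[C@@H]1B2OC(C)(C)C(C)(C)O2 | intermediate (not isolated)
5 | 1-[(1R,6S)-6-hydroxy-4-methylcyclohex-3-en-1-yl]ethan-1-one | CC(=O)[C@@H]1CC=C(C)C[C@@H]1O | intermediate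
6 | methyl acrylate (methyl prop-2-enoate) | C=CC(=O)OC | starting material
7 | methyl (4S)-4-hydroxy-4-[(1R,6S)-6-hydroxy-4-methylcyclohex-3-en-1-yl]pentanoate | COC(=O)CC[C@](C)(O)[C@@H]1CC=C(C)C[C@@H]1O | intermediate (not isolated)
8 | (5S)-5-[(1R,6S)-6-hydroxy-4-methylcyclohex-3-en-1-yl]-5-methyloxolan-2-one | O=C1O[C@](C)([C@@H]2CC=C(C)C[C@@H]2O)CC1 | intermediate
9 | (1S,6R)-3-methyl-6-[(2S)-2-methyl-5-oxooxolan-2-yl]cyclohex-3-en-1-yl 2,2,2-trifluoroacetate | O=C1O[C@](C)([C@@H]2CC=C(C)C[C@@H]2OC(=O)C(F)(F)F)CC1 | intermediate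
10 | (1S,3S,4R,6R)-1-methyl-4-[(2S)-2-methyl-5-oxooxolan-2-yl]-7-oxabicyclo[4.1.0]heptan-3-yl 2,2,2-trifluoroacetate | O=C1O[C@](C)([C@@H]2C[C@H]3O[C@@]3(C)C[C@@H]2OC(=O)C(F)(F)F)CC1 | intermediate
11 | (1S,2R,4R,5R)-5-bromo-4-hydroxy-5-methyl-2-[(2S)-2-methyl-5-oxooxolan-2-yl]cyclohexyl 2,2,2-trifluoroacetate | O=C1O[C@](C)([C@@H]2C[C@@H](O)[C@](C)(Br)C[C@@H]2OC(=O)C(F)(F)F)CC1 | intermediate (not isolated)
12 | (1S,2R,4S,5S)-4-bromo-5-chloro-5-methyl-2-[(2S)-2-methyl-5-oxooxolan-2-yl]cyclohexyl 2,2,2-trifluoroacetate | O=C1O[C@](C)([C@@H]2C[C@H](Br)[C@@](C)(Cl)C[C@@H]2OC(=O)C(F)(F)F)CC1 | intermediate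
13 | (5S)-5-[(1R,2S,4S,5S)-5-bromo-4-chloro-2-hydroxy-4-methylcyclohexyl]-5-methyloxolan-2-ol (anomer mixture) | OC1O[C@](C)([C@@H]2C[C@H](Br)[C@@](C)(Cl)C[C@@H]2O)CC1 | intermediate
14 | isopropyltriphenylphosphonium iodide | CC(C)[P+](c1ccccc1)(c1ccccc1)c1ccccc1.[I-] | starting material
15 | (1S,2R,4S,5S)-4-bromo-5-chloro-2-[(2S)-2-hydroxy-6-methylhept-5-en-2-yl]-5-methylcyclohexan-1-ol | CC(C)=CCC[C@](C)(O)[C@@H]1C[C@H](Br)[C@@](C)(Cl)C[C@@H]1O | intermediate
16 | (1S,2R,4S,5S)-4-bromo-2-[(2S,5R)-5-bromo-2,6,6-trimethyloxan-2-yl]-5-chloro-5-methylcyclohexan-1-ol | CC1(C)O[C@](C)([C@@H]2C[C@H](Br)[C@@](C)(Cl)C[C@@H]2O)CC[C@H]1Br | target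

**Step count and risks**
Total steps: 9. Longest linear sequence: 9 (fully linear from 1 and 2).

The three steps most likely to fail:

Step 2 (enantioselectivity and cis selectivity on an untested 1-acylcyclohexa-1,4-diene; base may also isomerise the skipped diene). The fallback sets out from 3 and comes back at 5. Compound 3 is borylated and oxidised with an achiral catalyst (CuCl, Xantphos, B2pin2, MeOH; then NaBO3·4H2O) to give racemic cis-1-(6-hydroxy-4-methylcyclohex-3-en-1-yl)ethan-1-one F1. Lipase-catalysed transesterification (Candida antarctica lipase B, vinyl acetate, t-BuOMe) then acylates the fast-reacting (6R) alcohol, as expected from the Kazlauskas rule, to (1R,6S)-6-acetyl-3-methylcyclohex-3-en-1-yl acetate F2. The unreacted alcohol is 5, which is separated by chromatography and continues in step 3.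

Step 3 (the ketyl may simply be reduced to the 1,3-diol, or the chelate may give poor facial control). The fallback sets out from 5 and comes back at 8. It replaces the one-electron ketyl coupling with a two-electron homoenolate addition. The titanium homoenolate Cl3TiCH2CH2CO2iPr, made from [(1-isopropoxycyclopropyl)oxy]trimethylsilane and TiCl4 and moderated with Ti(OiPr)4 for ketone addition, adds to the ketone of 5 through the corresponding O-titanate chelate with the same facial sense. This gives propan-2-yl (4S)-4-hydroxy-4-[(1R,6S)-6-hydroxy-4-methylcyclohex-3-en-1-yl]pentanoate F3, which lactonises to 8 on mild acid work-up.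

Step 6 (chloride may open the bromonium ion at the secondary carbon and the resulting diaxial isomer may not equilibrate, or the tertiary bromide may eliminate). The fallback sets out from 10 and comes back at 12. It puts the leaving group on the tertiary carbon so that chloride must enter there. Anhydrous CF3CO2H (CH2Cl2, −20 °C) opens 10 trans-diaxially at the tertiary carbon to give (1R,3S,4R,6R)-6-hydroxy-1-methyl-4-[(2S)-2-methyl-5-oxooxolan-2-yl]cyclohexane-1,3-diyl bis(2,2,2-trifluoroacetate) F4. Appel bromination (CBr4, PPh3, CH2Cl2) inverts the secondary carbinol to give (1R,3S,4R,6S)-6-bromo-1-methyl-4-[(2S)-2-methyl-5-oxooxolan-2-yl]cyclohexane-1,3-diyl bis(2,2,2-trifluoroacetate) F5. ZnCl2/HCl in Et2O then ionises the tertiary trifluoroacetate; the neighbouring bromine bridges the cation from its own face and chloride enters anti to it, giving 12.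

**Further compounds**
F1 | step 2 | racemic cis-1-(6-hydroxy-4-methylcyclohex-3-en-1-yl)ethan-1-one (1:1 mixture of 5 and its mirror image) | CC(=O)[C@@H]1CC=C(C)C[C@@H]1O.CC(=O)[C@H]1CC=C(C)C[C@H]1O
F2 | step 2 | (1R,6S)-6-acetyl-3-methylcyclohex-3-en-1-yl acetate | CC(=O)[C@H]1CC=C(C)C[C@H]1OC(C)=O
F3 | step 3 | propan-2-yl (4S)-4-hydroxy-4-[(1R,6S)-6-hydroxy-4-methylcyclohex-3-en-1-yl]pentanoate | CC(C)OC(=O)CC[C@](C)(O)[C@@H]1CC=C(C)C[C@@H]1O
F4 | step 6 | (1R,3S,4R,6R)-6-hydroxy-1-methyl-4-[(2S)-2-methyl-5-oxooxolan-2-yl]cyclohexane-1,3-diyl bis(2,2,2-trifluoroacetate) | O=C1O[C@](C)([C@@H]2C[C@@H](O)[C@](C)(OC(=O)C(F)(F)F)C[C@@H]2OC(=O)C(F)(F)F)CC1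
F5 | step 6 | (1R,3S,4R,6S)-6-bromo-1-methyl-4-[(2S)-2-methyl-5-oxooxolan-2-yl]cyclohexane-1,3-diyl bis(2,2,2-trifluoroacetate) | O=C1O[C@](C)([C@@H]2C[C@H](Br)[C@](C)(OC(=O)C(F)(F)F)C[C@@H]2OC(=O)C(F)(F)F)CC1
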